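The 14-membered carbocycle is opened at the bond between C4, the isopropyl-bearing tertiary allylic carbinol, and C3, the ring methylene that ends the two-carbon arm on the butenolide α-carbon C1 (14-oxabicyclo[11.2.1]hexadecane numbering). Both carbons are electrophilic in the precursor: C4 is the ketone of an (E)-γ-silyloxy enone and C3 a primary iodide. A reductive samarium Barbier macrocyclisation (SmI2, catalytic NiI2) reverses the polarity of C3, closes the carbocycle, creates the C4 carbinol and sets its configuration in one operation. The seco-iodo-enone arises by cross-metathesis of a butenolide fragment from (S)-linalool with an enone fragment from (S)-2-methylglycidol.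

Key step: step 11

Remark on the chemistry: (S)-(+)-linalool, (S)-2-methylglycidol and dimethyl (3-methyl-2-oxobutyl)phosphonate are taken as commercial materials of high enantiomeric and chemical purity.

Step 1
Reactants: 1 (S)-(+)-linalool
Product: 2 triethyl{[(3S)-3,7-dimethylocta-1,6-dien-3-yl]oxy}silane
Conditions: Et3SiOTf, 2,6-lutidine, CH2Cl2, 0 °C
Reagents that add atoms: triethylsilyl trifluoromethanesulfonate, CC[Si](CC)(CC)OS(=O)(=O)C(F)(F)F
Why: Silyl ether formation with the silyl triflate and a hindered pyridine base caps the tertiary allylic alcohol so that the aldehyde made next cannot close to a lactol, and the stereocentre is not touched.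

Step 2
Reactants: 2 triethylsilyl ether of (S)-linalool
Product: 3 (4S)-4-methyl-4-[(triethylsilyl)oxy]hex-5-enal
Conditions: O3, CH2Cl2, −78 °C (Sudan Red 7B end-point); then PPh3, −78 °C to rt
Reagents that add atoms: ozone, [O-][O+]=O
Why: Ozonolysis with reductive work-up should cleave only the electron-rich trisubstituted alkene, because the monosubstituted vinyl group beside the quaternary silyloxy carbon reacts far more slowly.

Step 3
Reactants: 4 methyl 2-[bis(2,2,2-trifluoroethoxy)phosphoryl]acetate, 5 tert-butyl(2-iodoethoxy)dimethylsilane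
Product: 6 methyl 2-[bis(2,2,2-trifluoroethoxy)phosphoryl]-4-[(tert-butyldimethylsilyl)oxy]butanoate (racemic)
Conditions: NaH, DMF, 0 °C to rt
Reagents that add atoms: none
Why: C-Alkylation of the sodium phosphonoacetate with the primary iodide (enolate alkylation) should give the α-substituted Still–Gennari reagent that carries the future two-carbon arm.

Step 4
Reactants: 3 (4S)-4-methyl-4-[(triethylsilyl)oxy]hex-5-enal, 6 α-substituted Still–Gennari phosphonate
Product: 8 methyl (2Z,4R,6S)-2-{2-[(tert-butyldimethylsilyl)oxy]ethyl}-6-methyl-4-[(phenylamino)oxy]-6-[(triethylsilyl)oxy]octa-2,7-dienoate, via aminoxy aldehyde 7 (not isolated)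
Conditions: nitrosobenzene, L-proline (20 mol %), MeCN, −20 °C; then added to 6, KN(SiMe3)2, 18-crown-6, THF, −78 °C
Reagents that add atoms: nitrosobenzene, O=Nc1ccccc1
Why: Proline-catalysed α-aminoxylation delivers the nitroso oxygen to one enamine face through a carboxylic-acid hydrogen-bonded transition state (L-proline should give the 2R aldehyde), and the in situ Still–Gennari Horner–Wadsworth–Emmons olefination under kinetic control should give the Z-trisubstituted enoate before the α-stereocentre can epimerise.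

Step 5
Reactants: 8 Z-enoate
Product: 11 (5R)-5-[(2S)-2-hydroxy-2-methylbut-3-en-1-yl]-3-(2-hydroxyethyl)furan-2(5H)-one, via hydroxy enoate 9 (not isolated), via bis-silyl butenolide 10 (not isolated)
Conditions: Zn, AcOH, THF, rt; filtration; then HF·pyridine, THF, 0 °C to rt
Reagents that add atoms: none
Why: Reductive N–O cleavage by zinc frees the γ-hydroxyl, which should lactonise at once onto the cis ester to form the butenolide, and fluoride then removes both silyl ethers without touching either stereocentre.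

Step 6
Reactants: 11 butenolide diol
Product: 12 (5R)-5-[(2S)-2-hydroxy-2-methylbut-3-en-1-yl]-3-(2-iodoethyl)furan-2(5H)-one
Conditions: I2, PPh3, imidazole, CH2Cl2, 0 °C
Reagents that add atoms: iodine, II
Why: Appel-type iodination should convert only the primary alcohol, because the tertiary allylic alcohol is too hindered to form the alkoxyphosphonium salt.

Step 7
Reactants: 13 (S)-2-methylglycidol
Product: 14 (2R)-2-methylpent-4-ene-1,2-diol
Conditions: CH2=CHMgBr (3 equiv), CuI (10 mol %), THF, −30 to 0 °C; aqueous NH4Cl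
Reagents that add atoms: vinylmagnesium bromide, C=C[Mg]Br
Why: Copper-catalysed Grignard opening of the 2,2-disubstituted epoxide (SN2 epoxide opening) occurs at the unsubstituted CH2 carbon, so the quaternary stereocentre is kept and only its descriptor changes.

Step 8
Reactants: 14 (2R)-2-methylpent-4-ene-1,2-diol, 15 dimethyl (3-methyl-2-oxobutyl)phosphonate
Product: 17 (4E,6R)-6-hydroxy-2,6-dimethylnona-4,8-dien-3-one, via hydroxy aldehyde 16 (not isolated)
Conditions: TEMPO (10 mol %), (diacetoxyiodo)benzene, CH2Cl2, rt; then 15, LiCl, iPr2NEt, MeCN, rt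
Reagents that add atoms: none
Why: Nitroxyl-catalysed oxidation converts only the primary alcohol to the α-hydroxy aldehyde, and Horner–Wadsworth–Emmons olefination under LiCl/amine conditions should give the E-enone without isolating that sensitive aldehyde.

Step 9
Reactants: 12 butenolide iodide, 17 enone fragment
Product: 18 (5R)-5-[(2S,3E,6R,7E)-2,6-dihydroxy-2,6,10-trimethyl-9-oxoundeca-3,7-dien-1-yl]-3-(2-iodoethyl)furan-2(5H)-one
Conditions: Hoveyda–Grubbs second-generation catalyst RuCl2(SIMes)(=CH-C6H4-2-OiPr) (10 mol %), 17 (3 equiv), CH2Cl2, 40 °C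
Reagents that add atoms: none
Why: Olefin cross-metathesis joins the allyl group of 17 to the vinyl group of the free tertiary allylic alcohol 12, the hindered partner homodimerising slowly and the allyl partner reversibly, and the quaternary allylic carbon should enforce the E-alkene.

Step 10
Reactants: 18 seco diol
Product: 19 (5R)-3-(2-iodoethyl)-5-{(2S,3E,6R,7E)-2,6,10-trimethyl-9-oxo-2,6-bis[(trimethylsilyl)oxy]undeca-3,7-dien-1-yl}furan-2(5H)-one
Conditions: N-(trimethylsilyl)imidazole, CH2Cl2, rt
Reagents that add atoms: N-(trimethylsilyl)imidazole, C[Si](C)(C)n1ccnc1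
Why: Neutral silyl transfer (silyl ether formation) caps both tertiary alcohols without enolising the butenolide or the ketone, removing the protons that would quench the organosamarium intermediate.

Step 11
Reactants: 19 bis-silylated iodo enone
Product: 21 (4S,5E,7R,9E,11S,13R)-4,7,11-trihydroxy-7,11-dimethyl-4-(propan-2-yl)-14-oxabicyclo[11.2.1]hexadeca-1(16),5,9-trien-15-one (target), via bis-silyl macrocycle 20 (not isolated)
Conditions: SmI2 (3 equiv), NiI2 (2 mol %), THF, 0 °C, slow addition of 19 (final 0.002 M); aqueous NaHCO3 work-up; then HF·pyridine, pyridine, THF, 0 °C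
Reagents that add atoms: none
Why: SmI2 reduces NiI2 to zerovalent nickel, which inserts into the primary C–I bond, and transmetalation to trivalent samarium gives a primary alkylsamarium that adds 1,2 to the tethered ketone, after which fluoride frees the two silylated alcohols. The closest known reaction type is the nickel-catalysed samarium Barbier reaction of alkyl iodides with ketones, together with samarium Barbier macrocyclisations of halo carbonyl compounds. The 14-membered carbocycle closes in a 14-exo-trig mode under high dilution, with the two E-alkenes and the butenolide restricting the chain. The new C4 stereocentre is under substrate control: the alkyl terminus must attack the Re face of the ketone, which is expected if the transition state keeps the isopropyl group and the samarium-bound oxygen on the periphery of the forming ring, away from the C7 quaternary carbon. The step needs C–I activation to outrun electron transfer to the enone or butenolide and 1,2- to outrun 1,4-addition; HMPA-free THF with nickel catalysis, the oxophilic samarium nucleophile and the quaternary carbon beside the enone β-position should secure this, while the silyl ethers prevent protonation.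

Compound list
1 | (S)-(+)-linalool, (3S)-3,7-dimethylocta-1,6-dien-3-ol | C=C[C@@](C)(O)CCC=C(C)C | starting material
2 | triethyl{[(3S)-3,7-dimethylocta-1,6-dien-3-yl]oxy}silane | C=C[C@@](C)(O[Si](CC)(CC)CC)CCC=C(C)C | intermediate
3 | (4S)-4-methyl-4-[(triethylsilyl)oxy]hex-5-enal | C=C[C@@](C)(O[Si](CC)(CC)CC)CCC=O | intermediate
4 | methyl 2-[bis(2,2,2-trifluoroethoxy)phosphoryl]acetate | COC(=O)CP(=O)(OCC(F)(F)F)OCC(F)(F)F | starting material
5 | tert-butyl(2-iodoethoxy)dimethylsilane | CC(C)(C)[Si](C)(C)OCCI | starting material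
6 | methyl 2-[bis(2,2,2-trifluoroethoxy)phosphoryl]-4-[(tert-butyldimethylsilyl)oxy]butanoate (racemic) | COC(=O)C(CCO[Si](C)(C)C(C)(C)C)P(=O)(OCC(F)(F)F)OCC(F)(F)F | intermediate
7 | (2R,4S)-4-methyl-2-[(phenylamino)oxy]-4-[(triethylsilyl)oxy]hex-5-enal | C=C[C@@](C)(O[Si](CC)(CC)CC)C[C@@H](ONc1ccccc1)C=O | intermediate
8 | methyl (2Z,4R,6S)-2-{2-[(tert-butyldimethylsilyl)oxy]ethyl}-6-methyl-4-[(phenylamino)oxy]-6-[(triethylsilyl)oxy]octa-2,7-dienoate | C=C[C@@](C)(O[Si](CC)(CC)CC)C[C@@H](ONc1ccccc1)/C=C(/CCO[Si](C)(C)C(C)(C)C)C(=O)OC | intermediate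
9 | methyl (2Z,4R,6S)-2-{2-[(tert-butyldimethylsilyl)oxy]ethyl}-4-hydroxy-6-methyl-6-[(triethylsilyl)oxy]octa-2,7-dienoate | C=C[C@@](C)(O[Si](CC)(CC)CC)C[C@@H](O)/C=C(/CCO[Si](C)(C)C(C)(C)C)C(=O)OC | intermediate
10 | (5R)-3-{2-[(tert-butyldimethylsilyl)oxy]ethyl}-5-{(2S)-2-methyl-2-[(triethylsilyl)oxy]but-3-en-1-yl}furan-2(5H)-one | C=C[C@@](C)(O[Si](CC)(CC)CC)C[C@@H]1C=C(CCO[Si](C)(C)C(C)(C)C)C(=O)O1 | intermediate
11 | (5R)-5-[(2S)-2-hydroxy-2-methylbut-3-en-1-yl]-3-(2-hydroxyethyl)furan-2(5H)-one | C=C[C@@](C)(O)C[C@@H]1C=C(CCO)C(=O)O1 | intermediate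
12 | (5R)-5-[(2S)-2-hydroxy-2-methylbut-3-en-1-yl]-3-(2-iodoethyl)furan-2(5H)-one | C=C[C@@](C)(O)C[C@@H]1C=C(CCI)C(=O)O1 | intermediate
13 | (S)-2-methylglycidol, [(2S)-2-methyloxiran-2-yl]methanol | C[C@]1(CO)CO1 | starting material
14 | (2R)-2-methylpent-4-ene-1,2-diol | C[C@](O)(CO)CC=C | intermediate
15 | dimethyl (3-methyl-2-oxobutyl)phosphonate | CC(C)C(=O)CP(=O)(OC)OC | starting material
16 | (2R)-2-hydroxy-2-methylpent-4-enal | C[C@](O)(C=O)CC=C | intermediate
17 | (4E,6R)-6-hydroxy-2,6-dimethylnona-4,8-dien-3-one | CC(C)C(=O)/C=C/[C@](C)(O)CC=C | intermediate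
18 | (5R)-5-[(2S,3E,6R,7E)-2,6-dihydroxy-2,6,10-trimethyl-9-oxoundeca-3,7-dien-1-yl]-3-(2-iodoethyl)furan-2(5H)-one | CC(C)C(=O)/C=C/[C@](C)(O)C/C=C/[C@@](C)(O)C[C@@H]1C=C(CCI)C(=O)O1 | intermediate
19 | (5R)-3-(2-iodoethyl)-5-{(2S,3E,6R,7E)-2,6,10-trimethyl-9-oxo-2,6-bis[(trimethylsilyl)oxy]undeca-3,7-dien-1-yl}furan-2(5H)-one | CC(C)C(=O)/C=C/[C@](C)(O[Si](C)(C)C)C/C=C/[C@@](C)(O[Si](C)(C)C)C[C@@H]1C=C(CCI)C(=O)O1 | intermediate
20 | (4S,5E,7R,9E,11S,13R)-4-hydroxy-7,11-dimethyl-4-(propan-2-yl)-7,11-bis[(trimethylsilyl)oxy]-14-oxabicyclo[11.2.1]hexadeca-1(16),5,9-trien-15-one | CC(C)[C@]1(O)/C=C/[C@](C)(O[Si](C)(C)C)C/C=C/[C@@](C)(O[Si](C)(C)C)C[C@@H]2C=C(CC1)C(=O)O2 | intermediate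
21 | (4S,5E,7R,9E,11S,13R)-4,7,11-trihydroxy-7,11-dimethyl-4-(propan-2-yl)-14-oxabicyclo[11.2.1]hexadeca-1(16),5,9-trien-15-one | CC(C)[C@]1(O)/C=C/[C@](C)(O)C/C=C/[C@@](C)(O)C[C@@H]2C=C(CC1)C(=O)O2 | target

Total step count: 11. Longest linear sequence: 8 steps (steps 1, 2, 4, 5, 6, 9, 10, 11, from (S)-linalool).

Steps most likely to fail

Step 11. Electron transfer from SmI2 to the γ-silyloxy enone (with loss of the silyloxy group) or to the butenolide may compete with activation of the C–I bond. The alkyl terminus may also add in conjugate fashion, enolise the isopropyl ketone, or attack the Si face of the ketone. The fallback sets out from 14 (through aldehyde 16) and from 12, returns at 20, and reverses the order in which the two carbon substituents reach C4. Aldehyde 16 is intercepted with (triphenylphosphoranylidene)acetaldehyde to give (2E,4R)-4-hydroxy-4-methylhepta-2,6-dienal F1. Cross-metathesis with 12 as in step 9 gives the iodo enal F2, and silylation as in step 10 gives its bis(trimethylsilyl) ether F3. CrCl2 with catalytic cobalt phthalocyanine CoC32H16N8 in DMF turns the iodide into an alkylchromium species that adds only to the aldehyde, closing the ring to the macrocyclic secondary allylic alcohol F4 (either epimer serves). Dess–Martin oxidation gives the macrocyclic enone F5. Isopropylcerium dichloride (iPrMgCl, CeCl3, THF, −78 °C) should then add 1,2 to the ring ketone from the periphery, leaving the lactone alone, to give 20, which is desilylated as in the second stage of step 11.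

Step 4. The α-aminoxy aldehyde may epimerise or decompose under the basic olefination, and the Z-selectivity for the trisubstituted enoate may erode, leaving an ester that cannot lactonise. The fallback sets out from 3 and returns at 11. After the same aminoxylation, aldehyde 7 is olefinated under LiCl/iPr2NEt with commercial diethyl (2-oxooxolan-3-yl)phosphonate to give the E-alkylidene lactone F6. Zn/AcOH cleaves the N–O bond to the hydroxy alkylidene lactone F7. Irradiation isomerises the exocyclic alkene, and the Z isomer is drained by translactonisation to the hydroxyethyl butenolide silyl ether F8. Both alkene isomers therefore converge, and the two-carbon arm is released as the free alcohol without a protecting group. HF·pyridine then gives 11.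

Step 9. Initiation at the hindered vinyl group of the tertiary carbinol may be slow, so that homodimerisation of 17 and catalyst deactivation by the hydroxy enone take over. The fallback sets out from 12 and 14 and returns at 18. The metathesis is run with the cheap diol 14 in large excess, which carries no enone, to give the triol iodide F9. Nitroxyl-catalysed oxidation of its primary alcohol, as in the first stage of step 8, gives the α-hydroxy aldehyde F10, and olefination with 15 as in step 8 gives 18.

Further compounds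
F1 | step 11 | (2E,4R)-4-hydroxy-4-methylhepta-2,6-dienal | O=C/C=C/[C@](C)(O)CC=C
F2 | step 11 | (2E,4R,6E,8S)-4,8-dihydroxy-9-[(2R)-4-(2-iodoethyl)-5-oxo-2,5-dihydrofuran-2-yl]-4,8-dimethylnona-2,6-dienal | O=C/C=C/[C@](C)(O)C/C=C/[C@@](C)(O)C[C@@H]1C=C(CCI)C(=O)O1
F3 | step 11 | (2E,4R,6E,8S)-9-[(2R)-4-(2-iodoethyl)-5-oxo-2,5-dihydrofuran-2-yl]-4,8-dimethyl-4,8-bis[(trimethylsilyl)oxy]nona-2,6-dienal | O=C/C=C/[C@](C)(O[Si](C)(C)C)C/C=C/[C@@](C)(O[Si](C)(C)C)C[C@@H]1C=C(CCI)C(=O)O1
F4 | step 11 | (5E,7R,9E,11S,13R)-4-hydroxy-7,11-dimethyl-7,11-bis[(trimethylsilyl)oxy]-14-oxabicyclo[11.2.1]hexadeca-1(16),5,9-trien-15-one (C4 epimers) | OC1/C=C/[C@](C)(O[Si](C)(C)C)C/C=C/[C@@](C)(O[Si](C)(C)C)C[C@@H]2C=C(CC1)C(=O)O2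
F5 | step 11 | (5E,7R,9E,11S,13R)-7,11-dimethyl-7,11-bis[(trimethylsilyl)oxy]-14-oxabicyclo[11.2.1]hexadeca-1(16),5,9-triene-4,15-dione | O=C1/C=C/[C@](C)(O[Si](C)(C)C)C/C=C/[C@@](C)(O[Si](C)(C)C)C[C@@H]2C=C(CC1)C(=O)O2
F6 | step 4 | (3E)-3-{(2R,4S)-4-methyl-2-[(phenylamino)oxy]-4-[(triethylsilyl)oxy]hex-5-en-1-ylidene}oxolan-2-one | C=C[C@@](C)(O[Si](CC)(CC)CC)C[C@@H](ONc1ccccc1)/C=C1\CCOC1=O
F7 | step 4 | (3E)-3-{(2R,4S)-2-hydroxy-4-methyl-4-[(triethylsilyl)oxy]hex-5-en-1-ylidene}oxolan-2-one | C=C[C@@](C)(O[Si](CC)(CC)CC)C[C@@H](O)/C=C1\CCOC1=O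
F8 | step 4 | (5R)-3-(2-hydroxyethyl)-5-{(2S)-2-methyl-2-[(triethylsilyl)oxy]but-3-en-1-yl}furan-2(5H)-one | C=C[C@@](C)(O[Si](CC)(CC)CC)C[C@@H]1C=C(CCO)C(=O)O1
F9 | step 9 | (5R)-5-[(2S,3E,6R)-2,6,7-trihydroxy-2,6-dimethylhept-3-en-1-yl]-3-(2-iodoethyl)furan-2(5H)-one | OC[C@](C)(O)C/C=C/[C@@](C)(O)C[C@@H]1C=C(CCI)C(=O)O1
F10 | step 9 | (2R,4E,6S)-2,6-dihydroxy-7-[(2R)-4-(2-iodoethyl)-5-oxo-2,5-dihydrofuran-2-yl]-2,6-dimethylhept-4-enal | O=C[C@](C)(O)C/C=C/[C@@](C)(O)C[C@@H]1C=C(CCI)C(=O)O1
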